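**Plan**
- Retrosynthesis first removes the 8-O-acetyl group and the benzyl groups on O3, O3' and O4', then restores the 5- and 8-methyl ethers, then cuts the C3–O bond, and finally opens ring C at C4a–C4, C4–C3 and O1–C2.
- The enabling feature is that C4 is a lone carbonyl carbon bridging C4a of ring A and the C3=C2 unit that carries ring B, with O1 ortho to C4a. Ring C therefore maps onto an ortho-iodophenol, carbon monoxide and an arylacetylene.
- Forward, ring A is taken from 2,3-dimethoxyphenol and completed by C–H borylation/oxidation at C5 and carbamate-directed iodination. Ring B is taken from 3,4-dibenzyloxybenzaldehyde, homologated to the alkyne.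
- Ring C, the only ring built, closes in the three-component carbonylative step. C3 is then hydroxylated and benzylated, ring A is unmasked through its 5,8-quinone, O8 is acetylated and the benzyl groups are hydrogenolysed.
- Stereochemistry: the target has no stereocentre and no configured double bond, so none has to be set.

Key step: step 7

Remark on the chemistry: the E descriptor given for the transient enaminone of the key step is lost on ring closure; the aryl acetate is assumed to survive neutral hydrogenolysis in an aprotic solvent.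

Step 1
Reactants: 1 2,3-dimethoxyphenol; 2 N,N-diethylcarbamoyl chloride
Product: 3 2,3-dimethoxyphenyl N,N-diethylcarbamate
Conditions: K2CO3, MeCN, reflux
Reagents that add atoms: none
Why: O-acylation of the phenoxide by the carbamoyl chloride (carbamate formation) is routine and installs the strongest oxygen-based group for the directed ortho metalation of step 4.

Step 2
Reactants: 3 2,3-dimethoxyphenyl N,N-diethylcarbamate
Product: 5 5-hydroxy-2,3-dimethoxyphenyl N,N-diethylcarbamate, via aryl pinacol boronate 4 (not isolated)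
Conditions: [Ir(OMe)(cod)]2 (1.5 mol%), 4,4'-di-tert-butyl-2,2'-bipyridine (3 mol%), B2pin2 (0.6 equiv), THF, 80 °C; then KHSO5 (as 2KHSO5·KHSO4·K2SO4), acetone/H2O, rt
Reagents that add atoms: bis(pinacolato)diboron, CC1(C)OB(OC1(C)C)B1OC(C)(C)C(C)(C)O1 (boryl group of 4 only); potassium peroxymonosulfate, [K+].[O-]S(=O)(=O)OO (oxygen of the new hydroxyl)
Why: Iridium-catalysed aromatic C–H borylation is sterically controlled and should select C5, the only ring C–H without an ortho substituent, and the arylboronate 4 is then converted into the phenol by peroxymonosulfate in the same flask (one-pot C–H borylation/oxidation) under conditions that leave the carbamate intact.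

Step 3
Reactants: 5 5-hydroxy-2,3-dimethoxyphenyl N,N-diethylcarbamate
Product: 6 2,3,5-trimethoxyphenyl N,N-diethylcarbamate
Conditions: MeI, K2CO3, acetone, reflux
Reagents that add atoms: iodomethane, CI
Why: Williamson etherification of the single free phenol with iodomethane and carbonate base is unambiguous.

Step 4
Reactants: 6 2,3,5-trimethoxyphenyl N,N-diethylcarbamate
Product: 8 2-iodo-3,5,6-trimethoxyphenyl N,N-diethylcarbamate, via aryllithium 7 (not isolated)
Conditions: s-BuLi, TMEDA, THF, −78 °C; then I2, −78 °C to rt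
Reagents that add atoms: iodine, [I][I]
Why: Directed ortho metalation by the O-carbamate places lithium at C6, the only position ortho to the carbamate and further acidified by the flanking 5-methoxy group, and iodinolysis of aryllithium 7 at −78 °C outruns the anionic ortho-Fries rearrangement.

Step 5
Reactants: 8 2-iodo-3,5,6-trimethoxyphenyl N,N-diethylcarbamate
Product: 9 2-iodo-3,5,6-trimethoxyphenol
Conditions: NaOH, EtOH/H2O, reflux; then aq. HCl
Reagents that add atoms: none
Why: Saponification of the aryl carbamate by acyl–oxygen cleavage frees the phenol while the electron-rich aryl iodide and the methyl ethers are inert to hydroxide.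

Step 6
Reactants: 10 3,4-dibenzyloxybenzaldehyde
Product: 11 4-ethynyl-1,2-dibenzyloxybenzene
Conditions: dimethyl (1-diazo-2-oxopropyl)phosphonate, K2CO3, MeOH/THF, rt
Reagents that add atoms: dimethyl (1-diazo-2-oxopropyl)phosphonate, COP(=O)(OC)C(=[N+]=[N-])C(C)=O (terminal alkyne carbon)
Why: Seyferth–Gilbert homologation in its Ohira–Bestmann form converts the aryl aldehyde into the terminal alkyne through olefination by the in situ diazomethylphosphonate anion, loss of N2 and 1,2-hydride shift, under carbonate/methanol conditions that do not touch benzyl ethers.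

Step 7
Reactants: 9 2-iodo-3,5,6-trimethoxyphenol; 11 4-ethynyl-1,2-dibenzyloxybenzene; 12 carbon monoxide
Product: 15 2-(3,4-dibenzyloxyphenyl)-5,7,8-trimethoxychromen-4-one, via ortho-hydroxyaryl ynone 13 (not isolated), via diethylamino enaminone 14 (not isolated)
Conditions: PdCl2(dppf) (5 mol%), CO (20 bar), Et2NH, 120 °C
Reagents that add atoms: none
Why: Zerovalent palladium, formed in situ from the divalent precatalyst PdCl2(dppf), inserts into the C–I bond of 9, carbon monoxide inserts to give an aroylpalladium species, and transfer of the amine-generated acetylide followed by reductive elimination forms C4a–C4 and C4–C3 in ynone 13. Diethylamine then adds to the triple bond to give enaminone 14, and the ortho hydroxyl closes ring C by 6-endo-trig addition to the amine-bearing carbon and loss of diethylamine, which forms O1–C2. The closest known reaction type is the palladium-catalysed carbonylative coupling of ortho-iodophenols with terminal arylacetylenes in secondary amines, which gives flavones. No stereocentre is created. The step needs six-membered closure to beat 5-exo-dig closure to the aurone, which is secured by the free ortho hydroxyl meeting an enaminone whose only electrophilic carbon is C2, and it needs carbonylation to outrun direct alkynylation, which CO pressure and the absence of copper secure. The ring A pattern is fixed by the substrate, because iodine sits on the only carbon flanked by the hydroxyl and a methoxy group.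

Step 8
Reactants: 15 2-(3,4-dibenzyloxyphenyl)-5,7,8-trimethoxychromen-4-one
Product: 18 2-(3,4-dibenzyloxyphenyl)-3-hydroxy-5,7,8-trimethoxychromen-4-one, via 3-lithioflavone 16 (not isolated), via flavon-3-yl dimethyl boronate 17 (not isolated)
Conditions: LiN(iPr)2, THF, −78 °C; B(OMe)3, −78 to 0 °C; then AcOH, 30% H2O2, 0 °C to rt
Reagents that add atoms: trimethyl borate, COB(OC)OC (boron and methoxy groups of 17 only); hydrogen peroxide, OO (oxygen of the 3-hydroxyl)
Why: The C3–H of a flavone is removed by LiN(iPr)2 at −78 °C (vinylic deprotonation alpha to the carbonyl), the lithio species 16 is trapped as boronate 17 and the C–B bond is oxidised to C–O by H2O2, a known flavone-to-flavonol sequence that benzyl and methyl ethers tolerate.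

Step 9
Reactants: 18 2-(3,4-dibenzyloxyphenyl)-3-hydroxy-5,7,8-trimethoxychromen-4-one
Product: 19 3-benzyloxy-2-(3,4-dibenzyloxyphenyl)-5,7,8-trimethoxychromen-4-one
Conditions: BnBr, K2CO3, DMF, 50 °C
Reagents that add atoms: benzyl bromide, BrCc1ccccc1
Why: Williamson benzylation of the only hydroxyl masks O3 so that it can neither be oxidised in step 10 nor compete for acetic anhydride in step 11.

Step 10
Reactants: 19 3-benzyloxy-2-(3,4-dibenzyloxyphenyl)-5,7,8-trimethoxychromen-4-one
Product: 21 3-benzyloxy-2-(3,4-dibenzyloxyphenyl)-5,8-dihydroxy-7-methoxychromen-4-one, via flavone-5,8-quinone 20 (not isolated)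
Conditions: (NH4)2Ce(NO3)6, MeCN/H2O, 0 °C; then aq. Na2S2O4, EtOAc, rt, under N2
Reagents that add atoms: water, O (the two quinone oxygens, kept as the 5- and 8-hydroxyl oxygens)
Why: Oxidative demethylation by tetravalent cerium converts the para-related 5- and 8-methoxy groups into the 5,8-quinone 20 (water delivers the carbonyl oxygens and the 7-methoxy group survives as a vinylogous ester), a transformation known for 5,7,8-trimethoxyflavones, and dithionite reduces the quinone to the hydroquinone while ring B, deactivated by conjugation with the pyranone, should stay untouched.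

Step 11
Reactants: 21 3-benzyloxy-2-(3,4-dibenzyloxyphenyl)-5,8-dihydroxy-7-methoxychromen-4-one
Product: 22 8-acetoxy-3-benzyloxy-2-(3,4-dibenzyloxyphenyl)-5-hydroxy-7-methoxychromen-4-one
Conditions: Ac2O (1.1 equiv), pyridine, CH2Cl2, 0 °C, under N2
Reagents that add atoms: acetic anhydride, CC(=O)OC(C)=O
Why: The 5-hydroxyl is tied to the C4 carbonyl by a strong intramolecular hydrogen bond and is much less nucleophilic than the free 8-hydroxyl, so a slight excess of acetic anhydride at 0 °C should acylate O8 only (chemoselective phenol acylation as in the partial alkylation of 5,8-dihydroxyflavones).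

Step 12
Reactants: 22 8-acetoxy-3-benzyloxy-2-(3,4-dibenzyloxyphenyl)-5-hydroxy-7-methoxychromen-4-one
Product: 23 gossypetin 7-methyl ether 8-acetate (8-acetoxy-2-(3,4-dihydroxyphenyl)-3,5-dihydroxy-7-methoxychromen-4-one)
Conditions: H2 (1 atm), Pd/C, EtOAc/THF, rt
Reagents that add atoms: none
Why: Catalytic hydrogenolysis over Pd/C cleaves the three benzyl ethers in an aprotic solvent without reducing the chromenone double bond or cleaving the aryl acetate, which has no neighbouring hydroxyl to migrate to.

**Compound list**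
1 | 2,3-dimethoxyphenol | COc1cccc(O)c1OC | starting material
2 | N,N-diethylcarbamoyl chloride | CCN(CC)C(=O)Cl | starting material
3 | 2,3-dimethoxyphenyl N,N-diethylcarbamate | CCN(CC)C(=O)Oc1cccc(OC)c1OC | intermediate
4 | 2,3-dimethoxy-5-(4,4,5,5-tetramethyl-1,3,2-dioxaborolan-2-yl)phenyl N,N-diethylcarbamate | CCN(CC)C(=O)Oc1cc(B2OC(C)(C)C(C)(C)O2)cc(OC)c1OC | intermediate (not isolated)
5 | 5-hydroxy-2,3-dimethoxyphenyl N,N-diethylcarbamate | CCN(CC)C(=O)Oc1cc(O)cc(OC)c1OC | intermediate
6 | 2,3,5-trimethoxyphenyl N,N-diethylcarbamate | CCN(CC)C(=O)Oc1cc(OC)cc(OC)c1OC | intermediate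
7 | 2-lithio-3,5,6-trimethoxyphenyl N,N-diethylcarbamate | CCN(CC)C(=O)Oc1c([Li])c(OC)cc(OC)c1OC | intermediate (not isolated)
8 | 2-iodo-3,5,6-trimethoxyphenyl N,N-diethylcarbamate | CCN(CC)C(=O)Oc1c(I)c(OC)cc(OC)c1OC | intermediate
9 | 2-iodo-3,5,6-trimethoxyphenol | Oc1c(I)c(OC)cc(OC)c1OC | intermediate
10 | 3,4-dibenzyloxybenzaldehyde | O=Cc1ccc(OCc2ccccc2)c(OCc2ccccc2)c1 | starting material
11 | 4-ethynyl-1,2-dibenzyloxybenzene | C#Cc1ccc(OCc2ccccc2)c(OCc2ccccc2)c1 | intermediate
12 | carbon monoxide | [C-]#[O+] | starting material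
13 | 3-(3,4-dibenzyloxyphenyl)-1-(2-hydroxy-3,4,6-trimethoxyphenyl)prop-2-yn-1-one | COc1cc(OC)c(C(=O)C#Cc2ccc(OCc3ccccc3)c(OCc3ccccc3)c2)c(O)c1OC | intermediate (not isolated)
14 | (E)-3-(3,4-dibenzyloxyphenyl)-3-(diethylamino)-1-(2-hydroxy-3,4,6-trimethoxyphenyl)prop-2-en-1-one | CCN(CC)/C(=C/C(=O)c1c(O)c(OC)c(OC)cc1OC)c1ccc(OCc2ccccc2)c(OCc2ccccc2)c1 | intermediate (not isolated)
15 | 2-(3,4-dibenzyloxyphenyl)-5,7,8-trimethoxychromen-4-one | COc1cc(OC)c2c(=O)cc(-c3ccc(OCc4ccccc4)c(OCc4ccccc4)c3)oc2c1OC | intermediate
16 | 2-(3,4-dibenzyloxyphenyl)-3-lithio-5,7,8-trimethoxychromen-4-one | COc1cc(OC)c2c(=O)c([Li])c(-c3ccc(OCc4ccccc4)c(OCc4ccccc4)c3)oc2c1OC | intermediate (not isolated)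
17 | dimethyl [2-(3,4-dibenzyloxyphenyl)-5,7,8-trimethoxy-4-oxochromen-3-yl]boronate | COc1cc(OC)c2c(=O)c(B(OC)OC)c(-c3ccc(OCc4ccccc4)c(OCc4ccccc4)c3)oc2c1OC | intermediate (not isolated)
18 | 2-(3,4-dibenzyloxyphenyl)-3-hydroxy-5,7,8-trimethoxychromen-4-one | COc1cc(OC)c2c(=O)c(O)c(-c3ccc(OCc4ccccc4)c(OCc4ccccc4)c3)oc2c1OC | intermediate
19 | 3-benzyloxy-2-(3,4-dibenzyloxyphenyl)-5,7,8-trimethoxychromen-4-one | COc1cc(OC)c2c(=O)c(OCc3ccccc3)c(-c3ccc(OCc4ccccc4)c(OCc4ccccc4)c3)oc2c1OC | intermediate
20 | 3-benzyloxy-2-(3,4-dibenzyloxyphenyl)-7-methoxychromene-4,5,8-trione | COC1=CC(=O)C2=C(OC(c3ccc(OCc4ccccc4)c(OCc4ccccc4)c3)=C(OCc3ccccc3)C2=O)C1=O | intermediate (not isolated)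
21 | 3-benzyloxy-2-(3,4-dibenzyloxyphenyl)-5,8-dihydroxy-7-methoxychromen-4-one | COc1cc(O)c2c(=O)c(OCc3ccccc3)c(-c3ccc(OCc4ccccc4)c(OCc4ccccc4)c3)oc2c1O | intermediate
22 | 8-acetoxy-3-benzyloxy-2-(3,4-dibenzyloxyphenyl)-5-hydroxy-7-methoxychromen-4-one | COc1cc(O)c2c(=O)c(OCc3ccccc3)c(-c3ccc(OCc4ccccc4)c(OCc4ccccc4)c3)oc2c1OC(C)=O | intermediate
23 | gossypetin 7-methyl ether 8-acetate | COc1cc(O)c2c(=O)c(O)c(-c3ccc(O)c(O)c3)oc2c1OC(C)=O | target

**Totals**
Total step count: 12. Longest linear sequence: 11 steps (steps 1–5, then 7–12, from 2,3-dimethoxyphenol).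

**Steps most likely to fail**

Step 7. Oxidative addition into the hindered, electron-rich C–I bond may be slow, so that direct alkynylation without CO uptake or five-membered closure competes and the pyranone forms incompletely. The fallback builds the ynone by polar chemistry and sets out from 9 and 11. Treatment of 9 with MOMCl and iPr2NEt in CH2Cl2 should give the methoxymethyl ether of 9, F1. Deprotonation of 11 with n-BuLi in THF at −78 °C and acylation with N-methoxy-N-methylcarbamoyl chloride should give N-methoxy-N-methyl-3-(3,4-dibenzyloxyphenyl)prop-2-ynamide F2. Iodine–magnesium exchange on the ether with i-PrMgCl·LiCl in THF at −20 °C and addition of the aryl Grignard to the amide should give the O-methoxymethyl ynone F3. HCl in MeOH removes the acetal and delivers 13, isolated this time. Warming 13 with Et2NH in EtOH takes it through 14 to 15, where the route resumes.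

Step 10. Single-electron oxidation of the benzyloxy-substituted ring B or of benzylic C–H bonds may compete with oxidation of ring A, or oxidation may stray to the ortho-quinone with loss of the 7-methyl group. The fallback makes ring B and O3 electron-poor before the oxidation and sets out from 19. Hydrogenolysis (H2, Pd/C, EtOAc/THF) should give 2-(3,4-dihydroxyphenyl)-3-hydroxy-5,7,8-trimethoxychromen-4-one F4. CbzCl and Et3N in CH2Cl2 at 0 °C should give the tris(benzyl carbonate) F5. (NH4)2Ce(NO3)6 in MeCN/H2O should then give the 7-methoxy-5,8-quinone tris(benzyl carbonate) F6, and aqueous Na2S2O4 the 5,8-dihydroxy tris(benzyl carbonate) F7. Ac2O and pyridine should give the 8-acetate tris(benzyl carbonate) F8. Hydrogenolysis of the three benzyl carbonates over Pd/C in EtOAc then returns to the route at 23.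

Step 8. Deprotonation at C3 may be incomplete, or amide addition at C2 and benzylic deprotonation may consume the flavone before the borate is added. The fallback replaces the base-mediated sequence by electrophilic oxygen transfer and sets out from 15. Dimethyldioxirane in acetone/CH2Cl2 at 0 °C should give the racemic cis-fused flavone 2,3-epoxide F9. Catalytic TsOH in CH2Cl2 opens it at C2, and loss of the C3 proton gives 18, where the route resumes.

**Further compounds**
F1 | step 7 | 2-iodo-3,5,6-trimethoxyphenyl methoxymethyl ether | COCOc1c(I)c(OC)cc(OC)c1OC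
F2 | step 7 | N-methoxy-N-methyl-3-(3,4-dibenzyloxyphenyl)prop-2-ynamide | CON(C)C(=O)C#Cc1ccc(OCc2ccccc2)c(OCc2ccccc2)c1
F3 | step 7 | 3-(3,4-dibenzyloxyphenyl)-1-[3,4,6-trimethoxy-2-(methoxymethoxy)phenyl]prop-2-yn-1-one | COCOc1c(C(=O)C#Cc2ccc(OCc3ccccc3)c(OCc3ccccc3)c2)c(OC)cc(OC)c1OC
F4 | step 10 | 2-(3,4-dihydroxyphenyl)-3-hydroxy-5,7,8-trimethoxychromen-4-one | COc1cc(OC)c2c(=O)c(O)c(-c3ccc(O)c(O)c3)oc2c1OC
F5 | step 10 | 5,7,8-trimethoxyflavone 3,3',4'-tris(benzyl carbonate) | COc1cc(OC)c2c(=O)c(OC(=O)OCc3ccccc3)c(-c3ccc(OC(=O)OCc4ccccc4)c(OC(=O)OCc4ccccc4)c3)oc2c1OC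
F6 | step 10 | 7-methoxyflavone-5,8-quinone 3,3',4'-tris(benzyl carbonate) | COC1=CC(=O)C2=C(OC(c3ccc(OC(=O)OCc4ccccc4)c(OC(=O)OCc4ccccc4)c3)=C(OC(=O)OCc3ccccc3)C2=O)C1=O
F7 | step 10 | 5,8-dihydroxy-7-methoxyflavone 3,3',4'-tris(benzyl carbonate) | COc1cc(O)c2c(=O)c(OC(=O)OCc3ccccc3)c(-c3ccc(OC(=O)OCc4ccccc4)c(OC(=O)OCc4ccccc4)c3)oc2c1O
F8 | step 10 | 8-acetoxy-5-hydroxy-7-methoxyflavone 3,3',4'-tris(benzyl carbonate) | COc1cc(O)c2c(=O)c(OC(=O)OCc3ccccc3)c(-c3ccc(OC(=O)OCc4ccccc4)c(OC(=O)OCc4ccccc4)c3)oc2c1OC(C)=O
F9 | step 8 | racemic cis-2,3-epoxy-2-(3,4-dibenzyloxyphenyl)-5,7,8-trimethoxychroman-4-one (one enantiomer drawn) | COc1cc(OC)c2C(=O)[C@H]3O[C@@]3(c4ccc(OCc5ccccc5)c(OCc5ccccc5)c4)Oc2c1OC
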